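## Structural features

The target 21 is a dearomatised acylphloroglucinol, numbered here as a chromene (O1, C2, C3, C4, C4a, C5 to C8, C8a). Ring A is the carbocycle C4a–C5–C6–C7–C8–C8a, with the quaternary carbon C6 between the ketones C5 and C7. Ring B is a 2,3-dimethyl dihydropyran fused at C4a–C8a, whose C4 enol and ring oxygen complete a vinylogous acid with the two ketones. C8 carries a 3-phenylpropanoic acid through its benzylic carbon, and C6 carries a prenyl group and a branched eleven-carbon chain, CH2–CH(CH=CMe2)–CH2CH2–C(Me)=CH2. Of the five stereocentres, C2 and C3 are adjacent (trans, S,S), the chain methine (R) is separated from the quaternary C6 (S) by one methylene, and the benzylic centre (R) stands alone. The fragile groups are the enolised β-triketone (acidic, open to retro-Claisen cleavage, epimerisable at C3 through its tautomers), the ring B ether (retro-oxa-Michael under base in the aromatic precursors), three alkenes that exclude acid, hydroboration and hydrogenation, and the free acid. The real difficulty is the all-carbon quaternary centre with two different chains, its relationship to a chain methine that no ring holds in place, and the differentiation of the three oxygens of the phloroglucinol core. The key step uses the aromatic form of ring A: there C6 bears the chain methylene ortho to the C5 phenol oxygen and the next chain atom is a methine carrying a latent aldehyde, the pattern left when an enamine adds to an ortho-quinone methide and the phenol oxygen closes a lactol.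

## Logic of the disconnections

21 ⇒ 20. The acid and the enol oxygen on C7 are rejoined as an enol lactone (acyl C–O bond). This hides the acid and one of the three ring oxygens in a ring that every earlier intermediate already contains, so ring A keeps a single free oxygen. The forward hydrolysis must leave the triketone, C6 and the alkenes alone.

20 ⇒ 19. The bond from C6 to the prenyl CH2 is cut. Only this lets ring A become aromatic, which removes the quaternary stereocentre and turns a sensitive dienone into a stable phenol. The forward step must alkylate carbon and not oxygen, at C6 and not at the para carbon, and on one face of a flat phenoxide, which calls for a metal-allyl electrophile under catalyst control.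

19 ⇒ 17. The double bond of the 2-methylpropenyl group is cut. This exposes an aldehyde carbon on the chain methine, stored as a lactol on the C5 oxygen, and removes three carbons. The forward olefination must neither epimerise the methine next to the transient aldehyde nor attack the aryl lactone.

17 ⇒ 12 + 15. The bond between the benzylic CH2 and the chain methine and the lactol C–O bond are cut. Here the phenol, the CH2 and the formyl-bearing methine line up as quinone methide plus enamine, so the whole chain is separated from the arene and the methine becomes the α-carbon of a linear aldehyde. The forward step needs a single quinone methide (guaranteed by the lactone in 12), catalyst control of the enamine face and a base mild enough for the lactone.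

15 ⇒ 14 ⇒ 13. Two functional-group changes without a skeletal cut lead back to a commercial acid. Forward, reduction and oxidation must leave the 1,1-disubstituted alkene untouched.

12 ⇒ 10. The aryl–CH2 and CH2–S bonds are cut, giving a one-carbon electrophile and a sulfinate. C6 is the only ring carbon of 10 that still bears hydrogen, so the site is fixed. The forward condensation must avoid joining two arenes through the methylene.

10 ⇒ 9 ⇒ 7. After the C5 oxygen is protected again, the O1–C2 bond of ring B is cut (retro-oxa-Michael). Ring B and both its stereocentres collapse to an achiral unsaturated acyl chain. The forward closure needs exactly one free phenol beside the acyl group, a chiral base to choose the face at C2, and an equilibration to place C3 trans.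

7 ⇒ 6 ⇒ 4 + 5. The aryl–acyl bond is traced back to an aryl ester, then the ester C–O bond is cut. Putting the acyl group first on the hindered phenol oxygen lets it migrate to that oxygen's only free ortho carbon, which settles the site of acylation and of the later ring closure together. The forward steps must esterify a hindered phenol without deconjugating the acid, and rearrange under a Lewis acid that spares the silyl ether and does not close ring B early.

4 ⇒ 3 ⇒ 1 + 2. The silyl group is removed, then the ring-to-benzylic-carbon bond and the lactone C–O bond are cut. The three ring positions of 1 are equivalent, so annulation with a three-carbon unit at the acid oxidation level can give only one constitution from two commercial materials. The forward steps need catalyst control of the benzylic centre, mono-annulation, and a silylation that tells the two remaining phenols apart by their surroundings.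

## Other disconnections considered

Alternative 1: The cut is the ring A bond between C5 (the carbonyl next to the quaternary carbon) and C4a, which unfolds ring A into the open-chain triketo ester A1.
- Forward step: base would deprotonate the methylene between the two acyl-side ketones of A1, and that carbon would attack the methyl ester on the quaternary carbon (Dieckmann-type Claisen condensation) to give the enolised trione A2. Ring B would follow by desilylation and cyclodehydration, and the phenylpropanoic acid by conjugate addition from the remaining ring CH2.
- In its favour: ring A is never aromatic, so the quaternary centre would be made in an acyclic ester by auxiliary-controlled enolate alkylation, with no C- versus O-allylation question. On this point the alternative is better than the chosen plan, whose step 12 relies on catalyst control over a flat phenoxide. The ring B stereocentres would come from an anti-aldol fragment of fixed configuration, at least equal to step 5.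
- Against it: A1 has two diketone methylenes of similar acidity and further enolisable positions, and only one of the possible carbanions leads to ring A. The ester is neopentyl-like, and O-cyclisation to pyranones or aldol closure to an aromatic ring are the usual fates of such chains. The folding is thermodynamically reasonable (it ends in a stabilised triketone anion) but poorly directed.
- Remaining problems after A2: the hydroxyl would have to condense with the ring carbonyl remote from the quaternary carbon rather than its neighbour. The benzylic centre would have to be set by a reversible Michael addition, whereas step 1 sets it on a symmetrical triol.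
- Step economy: weaker. A1 requires a linear build-up of a quaternary carbon with two stereodefined chains plus a protected triketide, while the chosen route takes all six ring A carbons and their oxygens from one commercial arene.

Alternative 2: The cut lies inside ring B (the C2–C3 bond and the bond from the ring oxygen to the enol ether carbon), so that ring B would be made first as dihydropyranone A5.
- Forward step: acetaldehyde A3 and the methoxy silyloxy diene A4 would combine under Ti(OiPr)4 and BINOL in a hetero-Diels–Alder (or Mukaiyama aldol/cyclisation) sequence, and acid work-up would complete the elimination to A5.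
- In its favour: both ring B stereocentres would be set in one catalytic step on a small, easily purified molecule, without a protecting group. For ring B alone this is equal to steps 3 to 5 of the chosen plan in control and slightly better in step count.
- Against it: the diene terminus that must bond to oxygen is fully substituted, which lowers reactivity and favours the stepwise aldol path, where the 2,3-cis/trans outcome is uncertain (C3 could be equilibrated later, as in the chosen plan). A3 is volatile and self-condenses under Lewis acids.
- Main weakness: A5 holds only eight carbons of the target and nothing of ring A. The quaternary centre, the chain methine, the benzylic centre and the whole carbocycle would still have to be built on its methyl group and C5, essentially by the chemistry of alternative 3. The disconnection is sound mechanistically but aimed at the easiest part of the molecule, and the overall sequence would be longer.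

Alternative 3: The cuts are the bond from the quaternary carbon C6 to C5 (the carbonyl next to ring B) and the bond from C8 to C7, so ring A would be assembled from the prenylated lactone A6 and the pyranone acid chloride A7.
- Forward step: the lithium enolate of A6 would be C-acylated by A7, creating the quaternary centre. Deprotonation of the pyranone methyl group (a vinylogous enolate) would then attack the lactone carbonyl, and ring opening would release the primary alcohol to give the bicyclic core A8.
- In its favour: it is convergent, and the chain methine is already present in A6, set by standard chemistry (equal in reliability to the chosen key step, though not catalytic). The six-membered lactone could relay that centre to the quaternary carbon by 1,3-induction during acylation, a substrate control element the chosen plan lacks at C6; on the quaternary centre this alternative may be the better one. The second bond formation is driven by the triketone anion.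
- Against it: acid chlorides tend to O-acylate hindered α-substituted lactone enolates, the β-keto lactone is prone to retro-Claisen cleavage, and the γ-deprotonation must compete with enolisation at C3 of the pyranone.
- Remaining problems after A8: the phenylpropanoic acid is still missing, so the benzylic centre would have to be introduced late by conjugate addition with less control than in step 1. The primary alcohol of A8 would have to be raised to the aldehyde oxidation level, where the neighbouring methine can epimerise, before the same Wittig reaction as in step 11 (equal risk there).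
- Step economy: counting the preparation of A6 and of A7 (which would itself come from A5), the sequence is clearly longer than the chosen one.

Key step: step 10

Numbering of the tricyclic intermediates (pyrano[2,3-f]chromene): O1, C2, C3, C4 (ketone), C4a, C5, C6, C6a, O7 (lactone oxygen), C8 (lactone carbonyl), C9, C10 (CHPh), C10a, C10b. C2 to C6 keep their numbers in 21; C6a becomes C7, C10a becomes C8 and C10b becomes C8a. Compounds 3 to 7 use chroman-2-one numbering (benzylic C4, oxygens on C5 and C7).

Assumption (remark on the chemistry): the sense of induction of the triazolium catalyst (step 1) and of the cinchona alkaloid (step 5; quinidine is specified because the 2S series is needed and its pseudoenantiomer quinine is taken to favour 2R in this type of closure) is assigned by analogy, the mirror-image or pseudoenantiomeric catalyst being used if the opposite sense is found; the kinetic product of the oxa-Michael closure is taken to be the cis isomer, hence the equilibration in the same flask.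

## Route

Step 1
Reactants: 1 phloroglucinol (benzene-1,3,5-triol); 2 (E)-cinnamaldehyde
Product: 3 (4R)-5,7-dihydroxy-4-phenylchroman-2-one
Conditions: 1 (2 equiv), (5aR,10bS)-2-mesityl-5a,10b-dihydro-4H,6H-indeno[2,1-b][1,2,4]triazolo[4,3-d][1,4]oxazin-2-ium chloride (10 mol %), DBU (15 mol %), 3,3',5,5'-tetra-tert-butyldiphenoquinone (1.1 equiv), THF, rt
Reagents that add atoms: none
Why: Oxidative carbene catalysis: the Breslow intermediate of 2 is oxidised to the α,β-unsaturated acyl azolium, a ring carbon of 1 adds in conjugate fashion (directly or after O-acylation and [3,3] shift) and the neighbouring phenol lactonises, releasing the carbene. The chiral triazolylidene sets the benzylic centre in the C–C bond-forming event; the three ring positions of 1 are equivalent, so only one monoadduct exists, and excess 1 suppresses a second annulation.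

Step 2
Reactants: 3 (4R)-5,7-dihydroxy-4-phenylchroman-2-one
Product: 4 (4R)-5-hydroxy-4-phenyl-7-[(triisopropylsilyl)oxy]chroman-2-one
Conditions: TIPSCl (1.05 equiv), imidazole, DMF, −20 → 0 °C
Reagents that add atoms: chlorotriisopropylsilane, CC(C)[Si](Cl)(C(C)C)C(C)C
Why: Sterically controlled silylation: the 7-OH is flanked by two ring hydrogens whereas the 5-OH sits in the bay next to the C4 benzylic centre, so a bulky silyl chloride in slight excess at low temperature should take the 7-OH; the lactone is inert to imidazole.

Step 3
Reactants: 4 (4R)-5-hydroxy-4-phenyl-7-[(triisopropylsilyl)oxy]chroman-2-one; 5 tiglic acid [(E)-2-methylbut-2-enoic acid]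
Product: 6 (4R)-2-oxo-4-phenyl-7-[(triisopropylsilyl)oxy]chroman-5-yl (E)-2-methylbut-2-enoate
Conditions: DCC (1.3 equiv), DMAP (20 mol %), CH2Cl2, 0 °C → rt
Reagents that add atoms: none
Why: Steglich esterification of the remaining hindered phenol; carbodiimide activation avoids the acid chloride/amine conditions that deconjugate α,β-unsaturated acyl groups through vinylketenes, and the E geometry of 5 is retained.

Step 4
Reactants: 6 (4R)-2-oxo-4-phenyl-7-[(triisopropylsilyl)oxy]chroman-5-yl (E)-2-methylbut-2-enoate
Product: 7 (4R)-5-hydroxy-6-[(E)-2-methylbut-2-enoyl]-4-phenyl-7-[(triisopropylsilyl)oxy]chroman-2-one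
Conditions: TiCl4 (1.5 equiv), CH2Cl2, −20 °C → rt; cold 1 M HCl
Reagents that add atoms: none
Why: Fries rearrangement through a titanium phenoxide/acylium pair delivers the acyl group to C6, the only free position ortho to the ester oxygen, and the product is held as a six-membered titanium chelate that keeps the phenol from adding to the enone until cold acidic work-up. The hindered, weakly Lewis-basic aryl silyl ether is expected to survive; a para shift to C8 would give an isomer without a phenol beside the enone, which cannot cyclise later and is removed.

Step 5
Reactants: 7 (4R)-5-hydroxy-6-[(E)-2-methylbut-2-enoyl]-4-phenyl-7-[(triisopropylsilyl)oxy]chroman-2-one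
Product: 9 (2S,3S,10R)-2,3-dimethyl-10-phenyl-5-[(triisopropylsilyl)oxy]-2,3,9,10-tetrahydro-4H,8H-pyrano[2,3-f]chromene-4,8-dione, via cis-chromanone 8 (not isolated)
Conditions: quinidine (20 mol %), PhCl, 10 °C; then MgI2 (1.2 equiv), Et3N (20 mol %), Et2O/PhCl, rt
Reagents that add atoms: none
Why: Intramolecular oxa-Michael addition under bifunctional cinchona catalysis (quinuclidine nitrogen as base for the phenol, C9 hydroxyl on the enone carbonyl) closes ring B; the alkaloid chooses the face of the β-carbon and so sets C2 (S), and only one phenol is free, so only one ring can form. Protonation of the enol should give mainly the cis isomer 8, and soft enolisation through the magnesium chelate then epimerises C3 alone to the diequatorial trans isomer (3S) without opening the ring. The centre inherited from 3 makes any C2 epimer a separable diastereomer.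

Step 6
Reactants: 9 (2S,3S,10R)-2,3-dimethyl-10-phenyl-5-[(triisopropylsilyl)oxy]-2,3,9,10-tetrahydro-4H,8H-pyrano[2,3-f]chromene-4,8-dione
Product: 10 (2S,3S,10R)-5-hydroxy-2,3-dimethyl-10-phenyl-2,3,9,10-tetrahydro-4H,8H-pyrano[2,3-f]chromene-4,8-dione
Conditions: HF·pyridine, THF, 0 °C → rt
Reagents that add atoms: none
Why: Fluoride cleavage of the aryl silyl ether under mildly acidic conditions, which avoid the retro-oxa-Michael opening of ring B and the lactone opening that a basic fluoride source could cause; the freed phenol is hydrogen-bonded to the C4 ketone.

Step 7
Reactants: 10 (2S,3S,10R)-5-hydroxy-2,3-dimethyl-10-phenyl-2,3,9,10-tetrahydro-4H,8H-pyrano[2,3-f]chromene-4,8-dione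
Product: 12 (2S,3S,10R)-5-hydroxy-2,3-dimethyl-6-[(4-methylbenzenesulfonyl)methyl]-10-phenyl-2,3,9,10-tetrahydro-4H,8H-pyrano[2,3-f]chromene-4,8-dione, via hydroxymethyl phenol 11 (not isolated)
Conditions: (CH2O)n (3 equiv), TolSO2Na (3 equiv), HCO2H/H2O (4:1), 40 °C
Reagents that add atoms: formaldehyde (as paraformaldehyde), C=O; sodium p-toluenesulfinate, Cc1ccc(cc1)S(=O)[O-].[Na+]
Why: Acid-mediated three-component Mannich-type sulfonylmethylation: the arene is hydroxymethylated at C6, its only free ring carbon (ortho to the C5 phenol, para to O1), and benzylic alcohol 11 ionises to the protonated quinone methide, which the sulfinate captures at sulfur. Excess formaldehyde and sulfinate keep the benzylic cation from being intercepted by a second arene.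

Step 8
Reactants: 13 5-methylhex-5-enoic acid
Product: 14 5-methylhex-5-en-1-ol
Conditions: LiAlH4, Et2O, 0 °C → rt; then H2O
Reagents that add atoms: none
Why: Hydride reduction of the carboxylic acid to the primary alcohol; the isolated 1,1-disubstituted alkene is inert to LiAlH4, whereas a borane would hydroborate it.

Step 9
Reactants: 14 5-methylhex-5-en-1-ol
Product: 15 5-methylhex-5-enal
Conditions: Dess–Martin periodinane (1.1 equiv), CH2Cl2, rt
Reagents that add atoms: none
Why: Dess–Martin oxidation stops at the aldehyde under neutral conditions and neither isomerises nor oxidises the alkene.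

Step 10
Reactants: 12 (2S,3S,10R)-5-hydroxy-2,3-dimethyl-6-[(4-methylbenzenesulfonyl)methyl]-10-phenyl-2,3,9,10-tetrahydro-4H,8H-pyrano[2,3-f]chromene-4,8-dione; 15 5-methylhex-5-enal
Product: 17 tetracyclic lactol [O5–CH(OH)–(R)-CH(CH2CH2C(CH3)=CH2)–CH2–C6 bridge on the (2S,3S,10R) tricycle; anomeric mixture], via ortho-quinone methide 16 (not isolated)
Conditions: 15 (2 equiv), (S)-2-[diphenyl(trimethylsilyloxy)methyl]pyrrolidine (20 mol %), Na2CO3 (1.5 equiv, powdered), CH2Cl2, 0 °C → rt
Reagents that add atoms: none
Why: Carbonate deprotonates the C5 phenol of 12 and the phenoxide expels p-toluenesulfinate (E1cB) to give ortho-quinone methide 16, a push–pull-stabilised but still strongly electrophilic acceptor whose reaction restores the aromatic ring. Aldehyde 15 condenses with the secondary amine to the E-enamine, which attacks the exocyclic methylene of 16 through the face not covered by the diphenyl(silyloxy)methyl group (stepwise Michael addition or asynchronous inverse-demand hetero-Diels–Alder reaction), forming the methylene–methine bond. The C5 phenoxide oxygen then closes on the iminium carbon (6-exo-trig, or the second bond of the formal [4+2] addition) to a cyclic N,O-aminal, and the water set free on enamine formation hydrolyses it, returning the amine and leaving the chroman-2-ol ring of 17, whose anomers converge in step 11. The closest known reaction type is the enamine-catalysed addition of aldehydes to ortho-quinone methides released from 2-(arylsulfonylmethyl)phenols, which gives 3-substituted chroman-2-ols. The new chain methine is controlled by the catalyst alone: with the (S)-amine the anti E-enamine is attacked from its unshielded face, placing formyl, arylmethyl and alkyl groups in the R arrangement (the same sense as in nitroalkene additions with this catalyst), and since the electrophilic carbon is a CH2 no second centre arises. Site selectivity is needed because two oxygens are ortho to C6; the lactone ties up the C6a oxygen, so only the C5 phenol can form a quinone methide and only it can close the lactol. The mild heterogeneous base and the hindered amine should spare the aryl lactone and the chromanone, and storage of the carbonyl carbon as aminal and then lactol keeps the α-branched centre largely out of reach of further enamine formation and so of epimerisation.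

Step 11
Reactants: 17 tetracyclic lactol (anomeric mixture)
Product: 19 (2S,3S,10R)-5-hydroxy-2,3-dimethyl-6-[(2R)-5-methyl-2-(2-methylprop-1-en-1-yl)hex-5-en-1-yl]-10-phenyl-2,3,9,10-tetrahydro-4H,8H-pyrano[2,3-f]chromene-4,8-dione, via open-chain phenol aldehyde 18 (not isolated)
Conditions: i-PrPPh3I (2.5 equiv), n-BuLi (2.4 equiv), THF, 0 °C; then 17, −78 → 0 °C
Reagents that add atoms: isopropyltriphenylphosphonium iodide, CC(C)[P+](c1ccccc1)(c1ccccc1)c1ccccc1.[I-]
Why: Wittig olefination of a lactol: the first equivalent of ylide deprotonates 17, which opens to the lithium phenoxide of aldehyde 18, and the aldehyde is converted into the trisubstituted alkene; no geometry question arises because the new alkene carbon carries two methyl groups. Low temperature and a small excess of ylide are chosen so that olefination outruns enolisation of the α-branched aldehyde; the ring ketone is deactivated as a vinylogous carboxylate and the aryl lactone is expected to react more slowly than the aldehyde.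

Step 12
Reactants: 19 (2S,3S,10R)-5-hydroxy-2,3-dimethyl-6-[(2R)-5-methyl-2-(2-methylprop-1-en-1-yl)hex-5-en-1-yl]-10-phenyl-2,3,9,10-tetrahydro-4H,8H-pyrano[2,3-f]chromene-4,8-dione
Product: 20 (2S,3S,6S,10R)-2,3-dimethyl-6-[(2R)-5-methyl-2-(2-methylprop-1-en-1-yl)hex-5-en-1-yl]-6-(3-methylbut-2-en-1-yl)-10-phenyl-2,3,9,10-tetrahydro-4H-pyrano[2,3-f]chromene-4,5,8(6H)-trione
Conditions: Pd2(dba)3·CHCl3 (2.5 mol %, zerovalent palladium), N,N'-(trans-cyclohexane-1,2-diyl)bis[2-(diphenylphosphanyl)benzamide] [DACH-phenyl Trost ligand, 7.5 mol %, enantiomer as required for the (6S) product], prenyl acetate (1.5 equiv), Cs2CO3 (1.2 equiv), toluene, rt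
Reagents that add atoms: prenyl acetate (3-methylbut-2-en-1-yl acetate), CC(C)=CCOC(C)=O
Why: Palladium-catalysed asymmetric allylic alkylation used as a dearomatisation: zerovalent palladium ionises prenyl acetate to the 1,1-dimethylallyl complex and the caesium phenoxide of 19 attacks its unsubstituted terminus through C6, the less hindered ortho carbon, giving the linear prenyl group and the 6,6-disubstituted dienone. O-Allylation is reversible under the catalyst whereas C-allylation is not, and prenyl acetate does not alkylate without the metal, so there is no uncatalysed background. The chiral pocket of the ligand selects the face of the planar phenoxide and sets C6 (S); the substrate's own centres are remote and should exert little bias, and the minor C6 epimer is a separable diastereomer.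

Step 13
Reactants: 20 (2S,3S,6S,10R)-2,3-dimethyl-6-[(2R)-5-methyl-2-(2-methylprop-1-en-1-yl)hex-5-en-1-yl]-6-(3-methylbut-2-en-1-yl)-10-phenyl-2,3,9,10-tetrahydro-4H-pyrano[2,3-f]chromene-4,5,8(6H)-trione
Product: 21 (3R)-3-[(2S,3S,6S)-4-hydroxy-2,3-dimethyl-6-[(2R)-5-methyl-2-(2-methylprop-1-en-1-yl)hex-5-en-1-yl]-6-(3-methylbut-2-en-1-yl)-5,7-dioxo-3,5,6,7-tetrahydro-2H-chromen-8-yl]-3-phenylpropanoic acid (CNP0155375.2)
Conditions: LiOH·H2O (3 equiv), THF/H2O (3:1), 0 °C → rt; then 1 M HCl to pH 3
Reagents that add atoms: lithium hydroxide, [Li+].[OH-]
Why: Saponification of the activated enol lactone: hydroxide attacks the acyl carbon, and acidification gives the free acid while the liberated enol tautomerises to the conjugated 4-hydroxy-5,7-dione form of 21. During the reaction the triketone is present as its unreactive delocalised anion, which protects C6 from retro-Claisen cleavage, and C3 stays in (or returns to) the favoured trans arrangement.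

## Compound list

1 | phloroglucinol | Oc1cc(O)cc(O)c1 | starting material
2 | (E)-cinnamaldehyde | O=C/C=C/c1ccccc1 | starting material
3 | (4R)-5,7-dihydroxy-4-phenylchroman-2-one | O=C1C[C@H](c2ccccc2)c2c(O)cc(O)cc2O1 | intermediate
4 | (4R)-5-hydroxy-4-phenyl-7-[(triisopropylsilyl)oxy]chroman-2-one | O=C1C[C@H](c2ccccc2)c2c(O)cc(O[Si](C(C)C)(C(C)C)C(C)C)cc2O1 | intermediate
5 | tiglic acid | C/C=C(\C)C(=O)O | starting material
6 | (4R)-2-oxo-4-phenyl-7-[(triisopropylsilyl)oxy]chroman-5-yl (E)-2-methylbut-2-enoate | O=C1C[C@H](c2ccccc2)c2c(OC(=O)/C(C)=C/C)cc(O[Si](C(C)C)(C(C)C)C(C)C)cc2O1 | intermediate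
7 | (4R)-5-hydroxy-6-[(E)-2-methylbut-2-enoyl]-4-phenyl-7-[(triisopropylsilyl)oxy]chroman-2-one | O=C1C[C@H](c2ccccc2)c2c(O)c(C(=O)/C(C)=C/C)c(O[Si](C(C)C)(C(C)C)C(C)C)cc2O1 | intermediate
8 | (2S,3R,10R)-2,3-dimethyl-10-phenyl-5-[(triisopropylsilyl)oxy]-2,3,9,10-tetrahydro-4H,8H-pyrano[2,3-f]chromene-4,8-dione (cis) | c1c(O[Si](C(C)C)(C(C)C)C(C)C)c2C(=O)[C@H](C)[C@H](C)Oc2c2[C@@H](c3ccccc3)CC(=O)Oc12 | intermediate (not isolated)
9 | (2S,3S,10R)-2,3-dimethyl-10-phenyl-5-[(triisopropylsilyl)oxy]-2,3,9,10-tetrahydro-4H,8H-pyrano[2,3-f]chromene-4,8-dione (trans) | c1c(O[Si](C(C)C)(C(C)C)C(C)C)c2C(=O)[C@@H](C)[C@H](C)Oc2c2[C@@H](c3ccccc3)CC(=O)Oc12 | intermediate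
10 | (2S,3S,10R)-5-hydroxy-2,3-dimethyl-10-phenyl-2,3,9,10-tetrahydro-4H,8H-pyrano[2,3-f]chromene-4,8-dione | c1c(O)c2C(=O)[C@@H](C)[C@H](C)Oc2c2[C@@H](c3ccccc3)CC(=O)Oc12 | intermediate
11 | (2S,3S,10R)-5-hydroxy-6-(hydroxymethyl)-2,3-dimethyl-10-phenyl-2,3,9,10-tetrahydro-4H,8H-pyrano[2,3-f]chromene-4,8-dione | OCc1c(O)c2C(=O)[C@@H](C)[C@H](C)Oc2c2[C@@H](c3ccccc3)CC(=O)Oc12 | intermediate (not isolated)
12 | (2S,3S,10R)-5-hydroxy-2,3-dimethyl-6-[(4-methylbenzenesulfonyl)methyl]-10-phenyl-2,3,9,10-tetrahydro-4H,8H-pyrano[2,3-f]chromene-4,8-dione | Cc1ccc(cc1)S(=O)(=O)Cc1c(O)c2C(=O)[C@@H](C)[C@H](C)Oc2c2[C@@H](c3ccccc3)CC(=O)Oc12 | intermediate (key-step precursor)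
13 | 5-methylhex-5-enoic acid | C=C(C)CCCC(=O)O | starting material
14 | 5-methylhex-5-en-1-ol | C=C(C)CCCCO | intermediate
15 | 5-methylhex-5-enal | C=C(C)CCCC=O | intermediate
16 | (2S,3S,10R)-2,3-dimethyl-6-methylidene-10-phenyl-2,3,9,10-tetrahydro-4H-pyrano[2,3-f]chromene-4,5,8(6H)-trione (ortho-quinone methide) | C=C1C(=O)C2C(=O)[C@@H](C)[C@H](C)OC=2C2[C@@H](c3ccccc3)CC(=O)OC1=2 | intermediate (not isolated)
17 | tetracyclic lactol: (2S,3S,10R) tricycle with O5 and C6 bridged by –CH(OH)–(R)-CH(CH2CH2C(CH3)=CH2)–CH2– (chroman-2-ol, anomeric mixture) | C=C(C)CC[C@@H]1Cc2c(OC1O)c1C(=O)[C@@H](C)[C@H](C)Oc1c1[C@@H](c3ccccc3)CC(=O)Oc21 | intermediate (key-step product)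
18 | (2R)-2-{[(2S,3S,10R)-5-hydroxy-2,3-dimethyl-4,8-dioxo-10-phenyl-2,3,9,10-tetrahydro-4H,8H-pyrano[2,3-f]chromen-6-yl]methyl}-5-methylhex-5-enal | C=C(C)CC[C@@H](C=O)Cc1c(O)c2C(=O)[C@@H](C)[C@H](C)Oc2c2[C@@H](c3ccccc3)CC(=O)Oc12 | intermediate (not isolated)
19 | (2S,3S,10R)-5-hydroxy-2,3-dimethyl-6-[(2R)-5-methyl-2-(2-methylprop-1-en-1-yl)hex-5-en-1-yl]-10-phenyl-2,3,9,10-tetrahydro-4H,8H-pyrano[2,3-f]chromene-4,8-dione | C=C(C)CC[C@@H](C=C(C)C)Cc1c(O)c2C(=O)[C@@H](C)[C@H](C)Oc2c2[C@@H](c3ccccc3)CC(=O)Oc12 | intermediate
20 | (2S,3S,6S,10R)-2,3-dimethyl-6-[(2R)-5-methyl-2-(2-methylprop-1-en-1-yl)hex-5-en-1-yl]-6-(3-methylbut-2-en-1-yl)-10-phenyl-2,3,9,10-tetrahydro-4H-pyrano[2,3-f]chromene-4,5,8(6H)-trione | C=C(C)CC[C@@H](C=C(C)C)C[C@@]1(CC=C(C)C)C(=O)C2C(=O)[C@@H](C)[C@H](C)OC=2C2=C1OC(=O)C[C@@H]2c1ccccc1 | intermediate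
21 | (3R)-3-[(2S,3S,6S)-4-hydroxy-2,3-dimethyl-6-[(2R)-5-methyl-2-(2-methylprop-1-en-1-yl)hex-5-en-1-yl]-6-(3-methylbut-2-en-1-yl)-5,7-dioxo-3,5,6,7-tetrahydro-2H-chromen-8-yl]-3-phenylpropanoic acid | C=C(C)CC[C@@H](C=C(C)C)C[C@@]1(CC=C(C)C)C(=O)C2=C(O)[C@@H](C)[C@H](C)OC2=C([C@H](CC(=O)O)c2ccccc2)C1=O | target

## Step count and least certain steps

Total: 13 steps. Longest linear sequence: 11 steps (steps 1 to 7 and 10 to 13); steps 8 and 9 are a two-step side branch.

Step 10 (key step). The most likely failure is unproductive consumption of the quinone methide (hydration back to 11, oligomerisation, N-alkylation of the catalyst) because enamine turnover is slow relative to release of this donor-stabilised acceptor; a second risk is loss of facial control if an uncatalysed enol pathway competes. Fallback: from 12 and 15, a stoichiometric chiral enamine is used instead of catalysis. Aldehyde 15 is condensed with (S)-2-(methoxymethyl)pyrrolidine to the preformed enamine (S)-2-(methoxymethyl)-1-[(1E)-5-methylhexa-1,5-dien-1-yl]pyrrolidine F1, which is present in excess while 16 is released from 12 with K2CO3 in CH2Cl2. The inverse-demand hetero-Diels–Alder reaction of this electron-rich alkene with the quinone methide should give the 2-aminochroman aminal F2, and dilute aqueous acetic acid hydrolyses it to lactol 17, where the route is rejoined. The auxiliary shields the same enamine face as the catalyst; its antipode is used if the sense is opposite.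

Step 12. The most likely failures are alkylation at oxygen or at the para carbon C10a instead of C6, and insufficient catalyst control of the C6 face (a mismatched pairing of ligand and substrate). Fallback: from 19, the lactone is opened first with LiOH in THF/H2O to the dihydroxy acid (3R)-3-{(2S,3S)-5,7-dihydroxy-2,3-dimethyl-6-[(2R)-5-methyl-2-(2-methylprop-1-en-1-yl)hex-5-en-1-yl]-4-oxochroman-8-yl}-3-phenylpropanoic acid F3. C6 now lies between two phenoxide oxygens, and prenyl bromide in cold aqueous KOH should alkylate it as in the classical lupulone-type alkylative dearomatisation of acylphloroglucinols. This gives 21 directly together with its C6 epimer F4, the two being separated by preparative chromatography; the route is rejoined at 21.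

Step 11. The most likely failure is enolisation of the transient α-branched aldehyde by the basic, hindered ylide (epimerisation of the chain methine), or deprotonation or acylation at the aryl lactone. Fallback: from 17, a non-basic Takai-type alkylidenation with the geminal dichromium reagent from 2,2-diiodopropane and CrCl2 (divalent chromium) in THF. This reagent is selective for aldehydes over ketones and esters and acts on the open form 18 in equilibrium with the lactol, giving 19 directly; this fallback makes no new compound (F0).

Step 4. The most likely failures are loss of the silyl group under the Lewis acid, chloride or phenol addition to the enone (premature, uncontrolled closure of ring B) and para migration. Fallback: from 4, the acyl group is built in three regiospecific operations without a Fries step. Magnesium-mediated ortho-formylation (MgCl2, Et3N, paraformaldehyde, MeCN) should give the aldehyde (4R)-5-hydroxy-2-oxo-4-phenyl-7-[(triisopropylsilyl)oxy]chromane-6-carbaldehyde F5. Nozaki–Hiyama–Kishi addition of (E)-2-bromobut-2-ene (CrCl2, divalent chromium; NiCl2 cat.; DMF), which tolerates the lactone, should give the allylic alcohol (4R)-5-hydroxy-6-[(E)-1-hydroxy-2-methylbut-2-en-1-yl]-4-phenyl-7-[(triisopropylsilyl)oxy]chroman-2-one F6. MnO2 oxidation then returns to 7.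

Step 7. The most likely failure is capture of the benzylic cation by a second molecule of 10 (methylene-bridged dimer), which is irreversible, whereas sulfone formation is reversible under acid. Fallback: from 10, a two-stage Mannich route. Aminomethylation with Eschenmoser's salt in CH2Cl2 should give the Mannich base (2S,3S,10R)-6-[(dimethylamino)methyl]-5-hydroxy-2,3-dimethyl-10-phenyl-2,3,9,10-tetrahydro-4H,8H-pyrano[2,3-f]chromene-4,8-dione F7, in which the benzylic carbon is never a free cation. Heating F7 with TolSO2Na in acetic acid exchanges dimethylamine for sulfinate through the quinone methide and returns to 12.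

## Further compounds

F1 | step 10 | (S)-2-(methoxymethyl)-1-[(1E)-5-methylhexa-1,5-dien-1-yl]pyrrolidine | C=C(C)CC/C=C/N1CCC[C@H]1COC
F2 | step 10 | 2-aminochroman aminal: lactol 17 with the anomeric OH replaced by (S)-2-(methoxymethyl)pyrrolidin-1-yl (anomeric mixture) | C=C(C)CC[C@@H]1Cc2c(OC1N1CCC[C@H]1COC)c1C(=O)[C@@H](C)[C@H](C)Oc1c1[C@@H](c3ccccc3)CC(=O)Oc21
F3 | step 12 | (3R)-3-{(2S,3S)-5,7-dihydroxy-2,3-dimethyl-6-[(2R)-5-methyl-2-(2-methylprop-1-en-1-yl)hex-5-en-1-yl]-4-oxochroman-8-yl}-3-phenylpropanoic acid | C=C(C)CC[C@@H](C=C(C)C)Cc1c(O)c2C(=O)[C@@H](C)[C@H](C)Oc2c([C@H](CC(=O)O)c2ccccc2)c1O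
F4 | step 12 | (3R)-3-[(2S,3S,6R)-4-hydroxy-2,3-dimethyl-6-[(2R)-5-methyl-2-(2-methylprop-1-en-1-yl)hex-5-en-1-yl]-6-(3-methylbut-2-en-1-yl)-5,7-dioxo-3,5,6,7-tetrahydro-2H-chromen-8-yl]-3-phenylpropanoic acid (C6 epimer of 21) | C=C(C)CC[C@@H](C=C(C)C)C[C@]1(CC=C(C)C)C(=O)C2=C(O)[C@@H](C)[C@H](C)OC2=C([C@H](CC(=O)O)c2ccccc2)C1=O
F0 | step 11 | none | none
F5 | step 4 | (4R)-5-hydroxy-2-oxo-4-phenyl-7-[(triisopropylsilyl)oxy]chromane-6-carbaldehyde | O=C1C[C@H](c2ccccc2)c2c(O)c(C=O)c(O[Si](C(C)C)(C(C)C)C(C)C)cc2O1
F6 | step 4 | (4R)-5-hydroxy-6-[(E)-1-hydroxy-2-methylbut-2-en-1-yl]-4-phenyl-7-[(triisopropylsilyl)oxy]chroman-2-one (carbinol epimers) | O=C1C[C@H](c2ccccc2)c2c(O)c(C(O)/C(C)=C/C)c(O[Si](C(C)C)(C(C)C)C(C)C)cc2O1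
F7 | step 7 | (2S,3S,10R)-6-[(dimethylamino)methyl]-5-hydroxy-2,3-dimethyl-10-phenyl-2,3,9,10-tetrahydro-4H,8H-pyrano[2,3-f]chromene-4,8-dione | CN(C)Cc1c(O)c2C(=O)[C@@H](C)[C@H](C)Oc2c2[C@@H](c3ccccc3)CC(=O)Oc12
A1 | alternative 1 | methyl (2S,8S,9S)-8-methyl-2-[(2R)-5-methyl-2-(2-methylprop-1-en-1-yl)hex-5-en-1-yl]-2-(3-methylbut-2-en-1-yl)-3,5,7-trioxo-9-[(triethylsilyl)oxy]decanoate | C=C(C)CC[C@@H](C=C(C)C)C[C@@](CC=C(C)C)(C(=O)OC)C(=O)CC(=O)CC(=O)[C@@H](C)[C@H](C)O[Si](CC)(CC)CC
A2 | alternative 1 | (6S)-3-hydroxy-6-[(2R)-5-methyl-2-(2-methylprop-1-en-1-yl)hex-5-en-1-yl]-6-(3-methylbut-2-en-1-yl)-2-[(2S,3S)-2-methyl-3-(triethylsilyloxy)butanoyl]cyclohex-2-ene-1,5-dione | C=C(C)CC[C@@H](C=C(C)C)C[C@@]1(CC=C(C)C)C(=O)C(C(=O)[C@@H](C)[C@H](C)O[Si](CC)(CC)CC)=C(O)CC1=O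
A3 | alternative 2 | acetaldehyde | CC=O
A4 | alternative 2 | (2E,4Z)-2-methoxy-4-(trimethylsilyloxy)hexa-2,4-diene | CO/C(C)=C/C(=C/C)O[Si](C)(C)C
A5 | alternative 2 | (2S,3S)-2,3,6-trimethyl-2,3-dihydro-4H-pyran-4-one | CC1=CC(=O)[C@@H](C)[C@H](C)O1
A6 | alternative 3 | (5R)-3-(3-methylbut-2-en-1-yl)-5-(3-methylbut-3-en-1-yl)oxan-2-one (C3 epimers) | C=C(C)CC[C@H]1COC(=O)C(CC=C(C)C)C1
A7 | alternative 3 | (2S,3S)-2,3,6-trimethyl-4-oxo-3,4-dihydro-2H-pyran-5-carbonyl chloride | CC1=C(C(=O)Cl)C(=O)[C@@H](C)[C@H](C)O1
A8 | alternative 3 | (2S,3S,6R)-4-hydroxy-6-[(2R)-2-(hydroxymethyl)-5-methylhex-5-en-1-yl]-2,3-dimethyl-6-(3-methylbut-2-en-1-yl)-2,3-dihydro-5H-chromene-5,7(6H)-dione | C=C(C)CC[C@@H](CO)C[C@@]1(CC=C(C)C)C(=O)C2=C(O)[C@@H](C)[C@H](C)OC2=CC1=O
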